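The all-cis 2,4,6-trisubstituted oxane ring (O1, C2–C6) is read as a fully reduced pyrylium ion. Everything rests on a [3+3] pyrylium annulation: 4-acetylphenyl acetate supplies O1–C2–C3, an aryl enone supplies C4–C5–C6, and one operation (Michael addition, cyclodehydration, hydride abstraction) forms C3–C4 and O1–C6. It exploits the 1,5-relationship of the two oxygen-bearing ring carbons C2 and C6 across the aryl-bearing C4. The precursors are two achiral ketones; the product is a flat pyrylium salt that already carries all three side chains. An enantioselective dearomatising hydrogenation then sets C2, C4 and C6 in one event, and acetylation, debenzylation and a Claisen–Schmidt condensation complete the chalcone.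

Key step: step 5

Remark: ring numbering used below is O1, C2 (bears the 4-oxygenated phenyl), C3, C4 (bears the trioxygenated aryl), C5, C6 (bears the arylethyl chain C7–C8); the target is the all-cis (2S,4R,6S) isomer. The ligand antipode that proves to give this series is used in step 6.

Step 1
Reactants: 1 2,4,6-trimethoxybenzaldehyde
Product: 2 2,6-dihydroxy-4-methoxybenzaldehyde
Conditions: AlCl3 (4 equiv), CH2Cl2, 0 °C to reflux; aq. HCl work-up
Reagents that add atoms: none
Why: Chelation-directed Lewis-acid demethylation: aluminium bound to the formyl oxygen activates only the two ortho methoxy groups for chloride attack, so the para methoxy group should survive.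

Step 2
Reactants: 2 2,6-dihydroxy-4-methoxybenzaldehyde
Product: 3 2,6-bis(benzyloxy)-4-methoxybenzaldehyde
Conditions: BnBr (2.5 equiv), K2CO3 (3 equiv), DMF, 60 °C
Reagents that add atoms: benzyl bromide, BrCc1ccccc1
Why: Williamson ether synthesis on both phenols; warm DMF overcomes their hydrogen bonding to the aldehyde.

Step 3
Reactants: 4 4-(4-hydroxyphenyl)butan-2-one
Product: 5 4-[4-(benzyloxy)phenyl]butan-2-one
Conditions: BnBr (1.1 equiv), K2CO3, acetone, reflux
Reagents that add atoms: benzyl bromide, BrCc1ccccc1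
Why: Williamson ether synthesis; carbonate deprotonates the phenol but not the ketone.

Step 4
Reactants: 3 2,6-bis(benzyloxy)-4-methoxybenzaldehyde; 5 4-[4-(benzyloxy)phenyl]butan-2-one
Product: 6 (E)-1-[2,6-bis(benzyloxy)-4-methoxyphenyl]-5-[4-(benzyloxy)phenyl]pent-1-en-3-one
Conditions: NaOH (aq.), EtOH, rt to 40 °C, 5 in slight excess
Reagents that add atoms: none
Why: Claisen–Schmidt condensation: under hydroxide the methyl alkyl ketone reacts through its methyl enolate with the non-enolisable aldehyde, and dehydration gives the conjugated E-enone.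

Step 5
Reactants: 6 (E)-1-[2,6-bis(benzyloxy)-4-methoxyphenyl]-5-[4-(benzyloxy)phenyl]pent-1-en-3-one; 7 4-acetylphenyl acetate
Product: 10 2-[4-(acetyloxy)phenyl]-4-[2,6-bis(benzyloxy)-4-methoxyphenyl]-6-{2-[4-(benzyloxy)phenyl]ethyl}pyrylium tetrafluoroborate, via 1,5-diketone 8 (not isolated), via 4H-pyran 9 (not isolated)
Conditions: 7 (3 equiv), Ph3C+ BF4− (1.2 equiv), BF3·OEt2 (2 equiv), ClCH2CH2Cl, 60 °C; precipitation with Et2O
Reagents that add atoms: triphenylcarbenium tetrafluoroborate, F[B-](F)(F)F.c1ccc(cc1)[C+](c1ccccc1)c1ccccc1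
Why: Lewis-acid activation of enone 6 lets the enol of 7 add through its methyl carbon C3 to the β-carbon C4 (Michael addition) to give diketone 8; the enol oxygen O1 of the aryl ketone then attacks the C6 carbonyl, loss of water gives 4H-pyran 9, and the trityl cation abstracts hydride from C4–H to leave the aromatic pyrylium ion. The closest known reaction type is the classical pyrylium salt synthesis from a methyl ketone and a chalcone-type enone in the presence of a hydride acceptor. The one ring closed is the oxygen heterocycle, by 6-exo-trig attack of O1 on the C6 carbonyl followed by dehydration, so that a C3–C2–O1 unit and a C4–C5–C6 unit are joined in a [3+3] sense. No stereocentre survives the step: the C4 centre of 8 and 9 is erased on aromatisation, and C2, C4 and C6 are all set in step 6. The step needs chemoselectivity for the cross reaction and for O- over C-cyclisation: 7 has a single enolisable site and is used in excess to outrun self-condensation of 6 through its C7 methylene, and irreversible aromatisation should drain the reversible hemiketal manifold before a Robinson-type aldol closure of 8 can compete.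

Step 6
Reactants: 10 2-[4-(acetyloxy)phenyl]-4-[2,6-bis(benzyloxy)-4-methoxyphenyl]-6-{2-[4-(benzyloxy)phenyl]ethyl}pyrylium tetrafluoroborate
Product: 11 4-[(2S,4R,6S)-4-[2,6-bis(benzyloxy)-4-methoxyphenyl]-6-{2-[4-(benzyloxy)phenyl]ethyl}oxan-2-yl]phenyl acetate
Conditions: [Ir(cod)Cl]2 (2 mol %), SegPhos (4.4 mol %, antipode giving the 2S,4R,6S product), H2 (50 bar), 2,6-di-tert-butyl-4-methylpyridine (1.0 equiv), CH2Cl2, 25 °C
Reagents that add atoms: none
Why: Proposed new method: the iridium hydride formed by heterolysis of H2 transfers hydride outer-sphere to an α-carbon of the pyrylium ion, the hindered pyridinium buffer re-protonates the resulting dienol ether to a conjugated oxocarbenium ion, and two further hydride/proton relays finish the reduction; the chiral ligand controls the first irreversible hydride transfer and the later hydrides add to half-chair oxocarbenium ions on the face that places each new substituent equatorial, so the all-equatorial, all-cis (2S,4R,6S) oxane should result with three stereocentres set in one event; the closest known reaction types are the Ir–bisphosphine asymmetric hydrogenation of pyridinium salts to cis-piperidines, the Ru–diamine asymmetric hydrogenation of isochromenylium ions and the all-cis heterogeneous hydrogenation of pyrylium salts.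

Step 7
Reactants: 11 4-[(2S,4R,6S)-4-[2,6-bis(benzyloxy)-4-methoxyphenyl]-6-{2-[4-(benzyloxy)phenyl]ethyl}oxan-2-yl]phenyl acetate
Product: 12 4-[(2S,4R,6S)-4-[3-acetyl-2,6-bis(benzyloxy)-4-methoxyphenyl]-6-{2-[4-(benzyloxy)phenyl]ethyl}oxan-2-yl]phenyl acetate
Conditions: AcOH (3 equiv) premixed with (CF3CO)2O (2 equiv), CH2Cl2, 0 °C to rt
Reagents that add atoms: acetic acid, CC(=O)O
Why: Friedel–Crafts acylation by the mixed acetic trifluoroacetic anhydride: only the 1,3,5-trioxygenated ring is nucleophilic enough, its two free positions are equivalent, and the acetoxy group on the C2 aryl keeps the benzylic C2–O1 bond from ionising.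

Step 8
Reactants: 12 4-[(2S,4R,6S)-4-[3-acetyl-2,6-bis(benzyloxy)-4-methoxyphenyl]-6-{2-[4-(benzyloxy)phenyl]ethyl}oxan-2-yl]phenyl acetate
Product: 13 4-[(2S,4R,6S)-4-(3-acetyl-2,6-dihydroxy-4-methoxyphenyl)-6-[2-(4-hydroxyphenyl)ethyl]oxan-2-yl]phenyl acetate
Conditions: H2 (1 atm), 10% Pd/C, EtOAc–MeOH, rt
Reagents that add atoms: none
Why: Hydrogenolysis of the three benzyl aryl ethers over palladium; the chelated aryl ketone, the aryl acetate and the acetoxy-deactivated benzylic C2–O1 bond should be left intact.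

Step 9
Reactants: 13 4-[(2S,4R,6S)-4-(3-acetyl-2,6-dihydroxy-4-methoxyphenyl)-6-[2-(4-hydroxyphenyl)ethyl]oxan-2-yl]phenyl acetate; 14 4-(oxan-2-yloxy)benzaldehyde
Product: 16 (E)-1-{2,4-dihydroxy-3-[(2S,4R,6S)-2-(4-hydroxyphenyl)-6-[2-(4-hydroxyphenyl)ethyl]oxan-4-yl]-6-methoxyphenyl}-3-(4-hydroxyphenyl)prop-2-en-1-one, via tetrahydropyranyl ether chalcone 15 (not isolated)
Conditions: KOH (50% aq., excess), EtOH, rt; aq. HCl to pH 5, extraction; crude in MeOH, PPTS (cat.), 40 °C
Reagents that add atoms: none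
Why: Claisen–Schmidt condensation of the acetophenone enolate with the acetal-protected aldehyde gives the E-enone while hydroxide removes the aryl acetate, and mild acid methanolysis of the tetrahydropyranyl acetal frees the last phenol; the all-equatorial oxane is the thermodynamic isomer, so reversible opening at C2 through a quinone methide should not erode it.

Compound list
1 | 2,4,6-trimethoxybenzaldehyde | COc1cc(OC)c(C=O)c(OC)c1 | starting material
2 | 2,6-dihydroxy-4-methoxybenzaldehyde | COc1cc(O)c(C=O)c(O)c1 | intermediate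
3 | 2,6-bis(benzyloxy)-4-methoxybenzaldehyde | COc1cc(OCc2ccccc2)c(C=O)c(OCc2ccccc2)c1 | intermediate
4 | 4-(4-hydroxyphenyl)butan-2-one (raspberry ketone) | CC(=O)CCc1ccc(O)cc1 | starting material
5 | 4-[4-(benzyloxy)phenyl]butan-2-one | CC(=O)CCc1ccc(OCc2ccccc2)cc1 | intermediate
6 | (E)-1-[2,6-bis(benzyloxy)-4-methoxyphenyl]-5-[4-(benzyloxy)phenyl]pent-1-en-3-one | COc1cc(OCc2ccccc2)c(/C=C/C(=O)CCc2ccc(OCc3ccccc3)cc2)c(OCc2ccccc2)c1 | intermediate
7 | 4-acetylphenyl acetate | CC(=O)Oc1ccc(cc1)C(C)=O | starting material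
8 | 4-{3-[2,6-bis(benzyloxy)-4-methoxyphenyl]-7-[4-(benzyloxy)phenyl]-5-oxoheptanoyl}phenyl acetate (racemic 1,5-diketone) | CC(=O)Oc1ccc(cc1)C(=O)CC(CC(=O)CCc1ccc(OCc2ccccc2)cc1)c1c(OCc2ccccc2)cc(OC)cc1OCc1ccccc1 | intermediate
9 | 4-{4-[2,6-bis(benzyloxy)-4-methoxyphenyl]-6-{2-[4-(benzyloxy)phenyl]ethyl}-4H-pyran-2-yl}phenyl acetate (racemic) | CC(=O)Oc1ccc(cc1)C1=CC(C=C(CCc2ccc(OCc3ccccc3)cc2)O1)c1c(OCc2ccccc2)cc(OC)cc1OCc1ccccc1 | intermediate
10 | 2-[4-(acetyloxy)phenyl]-4-[2,6-bis(benzyloxy)-4-methoxyphenyl]-6-{2-[4-(benzyloxy)phenyl]ethyl}pyrylium tetrafluoroborate | CC(=O)Oc1ccc(cc1)-c1cc(-c2c(OCc3ccccc3)cc(OC)cc2OCc2ccccc2)cc(CCc2ccc(OCc3ccccc3)cc2)[o+]1.F[B-](F)(F)F | intermediate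
11 | 4-[(2S,4R,6S)-4-[2,6-bis(benzyloxy)-4-methoxyphenyl]-6-{2-[4-(benzyloxy)phenyl]ethyl}oxan-2-yl]phenyl acetate (all-cis) | COc1cc(OCc2ccccc2)c([C@@H]2C[C@H](CCc3ccc(OCc4ccccc4)cc3)O[C@H](c3ccc(OC(C)=O)cc3)C2)c(OCc2ccccc2)c1 | intermediate
12 | 4-[(2S,4R,6S)-4-[3-acetyl-2,6-bis(benzyloxy)-4-methoxyphenyl]-6-{2-[4-(benzyloxy)phenyl]ethyl}oxan-2-yl]phenyl acetate | COc1cc(OCc2ccccc2)c([C@@H]2C[C@H](CCc3ccc(OCc4ccccc4)cc3)O[C@H](c3ccc(OC(C)=O)cc3)C2)c(OCc2ccccc2)c1C(C)=O | intermediate
13 | 4-[(2S,4R,6S)-4-(3-acetyl-2,6-dihydroxy-4-methoxyphenyl)-6-[2-(4-hydroxyphenyl)ethyl]oxan-2-yl]phenyl acetate | COc1cc(O)c([C@@H]2C[C@H](CCc3ccc(O)cc3)O[C@H](c3ccc(OC(C)=O)cc3)C2)c(O)c1C(C)=O | intermediate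
14 | 4-(oxan-2-yloxy)benzaldehyde (racemic tetrahydropyranyl ether of 4-hydroxybenzaldehyde) | O=Cc1ccc(OC2CCCCO2)cc1 | starting material
15 | (E)-1-{2,4-dihydroxy-3-[(2S,4R,6S)-2-(4-hydroxyphenyl)-6-[2-(4-hydroxyphenyl)ethyl]oxan-4-yl]-6-methoxyphenyl}-3-[4-(oxan-2-yloxy)phenyl]prop-2-en-1-one (both epimers at the acetal carbon; present as phenoxides in the flask) | COc1cc(O)c([C@@H]2C[C@H](CCc3ccc(O)cc3)O[C@H](c3ccc(O)cc3)C2)c(O)c1C(=O)/C=C/c1ccc(OC2CCCCO2)cc1 | intermediate
16 | (E)-1-{2,4-dihydroxy-3-[(2S,4R,6S)-2-(4-hydroxyphenyl)-6-[2-(4-hydroxyphenyl)ethyl]oxan-4-yl]-6-methoxyphenyl}-3-(4-hydroxyphenyl)prop-2-en-1-one (CNP0215517.1) | COc1cc(O)c([C@@H]2C[C@H](CCc3ccc(O)cc3)O[C@H](c3ccc(O)cc3)C2)c(O)c1C(=O)/C=C/c1ccc(O)cc1 | target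

Total step count: 9
Longest linear sequence: 8 steps (1 → 2 → 3 → 6 → 10 → 11 → 12 → 13 → 16; step 3 is a one-step side branch).

Steps most likely to fail

1. Step 6 (bears the label). The hydride may add to an α-carbon to give a 2H-pyran that opens electrocyclically to a dienone and is reduced to acyclic ketones. The first hydride transfer may be poorly enantioselective. In a stepwise ionic pathway the facial course at C4 may deliver the C4 epimer, and the acid set free may ionise the C2–O1 bond. The fallback uses known chemistry, sets out from enone 6 and returns at 11. 3-(4-Hydroxyphenyl)-3-oxopropanoic acid F1, made fresh by saponification of its commercial ethyl ester, would add to 6 in an organocatalytic decarboxylative Michael reaction (9-amino-9-deoxy-epi-cinchona primary amine salt, iminium activation, pseudoenantiomer chosen for the R adduct) to give (3R)-3-[2,6-bis(benzyloxy)-4-methoxyphenyl]-7-[4-(benzyloxy)phenyl]-1-(4-hydroxyphenyl)heptane-1,5-dione F2. Acetylation (Ac2O, pyridine) would give the acetate F3, the R enantiomer of 8. Asymmetric transfer hydrogenation with RuCl[(S,S)-TsDPEN](p-cymene) and HCO2H–Et3N should reduce only the aryl ketone, to the (1S,3S)-hydroxy ketone F4. Reductive etherification (Et3SiH, TMSOTf, CH2Cl2, −78 °C) through the cyclic oxocarbenium ion, with axial hydride delivery, would close O1–C6 and give 11.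

2. Step 5. Enone 6 may self-condense through its C7 methylene, diketone 8 may close by a Robinson-type aldol (C7 onto C2) instead of through oxygen, hydride abstraction from the hindered C4–H of 9 by the bulky trityl cation may be slow, and the Lewis acid may cleave or shift benzyl ethers. The fallback sets out from aldehyde 3 and returns at 10. Ohira–Bestmann homologation would give 1,3-bis(benzyloxy)-2-ethynyl-5-methoxybenzene F5. Its lithium acetylide would be acylated with 3-[4-(benzyloxy)phenyl]-N-methoxy-N-methylpropanamide F6 (from the commercial acid) to give the ynone 1-[2,6-bis(benzyloxy)-4-methoxyphenyl]-5-[4-(benzyloxy)phenyl]pent-1-yn-3-one F7. Condensation of F7 with 7 under HBF4·OEt2 (Michael addition of the enol to the ynone, then cyclodehydration of the ene-dione) gives 10 without a hydride acceptor, because the ynone is already at the pyrylium oxidation level.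

3. Step 9. Enolisation of the polyphenolate acetophenone may be too slow, so that condensation stays incomplete while the material sits in strong base. The fallback sets out from 13 and returns at 16. Protection of the two non-chelated phenols (MOMCl, iPr2NEt) would give 4-[(2S,4R,6S)-4-[3-acetyl-2-hydroxy-4-methoxy-6-(methoxymethoxy)phenyl]-6-{2-[4-(methoxymethoxy)phenyl]ethyl}oxan-2-yl]phenyl acetate F8. Claisen–Schmidt condensation with commercial 4-(methoxymethoxy)benzaldehyde (KOH, EtOH; the aryl acetate is lost) would give the protected chalcone (E)-1-{2-hydroxy-3-[(2S,4R,6S)-2-(4-hydroxyphenyl)-6-{2-[4-(methoxymethoxy)phenyl]ethyl}oxan-4-yl]-6-methoxy-4-(methoxymethoxy)phenyl}-3-[4-(methoxymethoxy)phenyl]prop-2-en-1-one F9. HCl in MeOH would remove the three MOM groups to give 16.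

Further compounds
F1 | step 6 | 3-(4-hydroxyphenyl)-3-oxopropanoic acid | OC(=O)CC(=O)c1ccc(O)cc1
F2 | step 6 | (3R)-3-[2,6-bis(benzyloxy)-4-methoxyphenyl]-7-[4-(benzyloxy)phenyl]-1-(4-hydroxyphenyl)heptane-1,5-dione | COc1cc(OCc2ccccc2)c([C@@H](CC(=O)c2ccc(O)cc2)CC(=O)CCc2ccc(OCc3ccccc3)cc2)c(OCc2ccccc2)c1
F3 | step 6 | 4-{(3R)-3-[2,6-bis(benzyloxy)-4-methoxyphenyl]-7-[4-(benzyloxy)phenyl]-5-oxoheptanoyl}phenyl acetate | COc1cc(OCc2ccccc2)c([C@@H](CC(=O)c2ccc(OC(C)=O)cc2)CC(=O)CCc2ccc(OCc3ccccc3)cc2)c(OCc2ccccc2)c1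
F4 | step 6 | 4-{(1S,3S)-3-[2,6-bis(benzyloxy)-4-methoxyphenyl]-7-[4-(benzyloxy)phenyl]-1-hydroxy-5-oxoheptyl}phenyl acetate | COc1cc(OCc2ccccc2)c([C@@H](C[C@H](O)c2ccc(OC(C)=O)cc2)CC(=O)CCc2ccc(OCc3ccccc3)cc2)c(OCc2ccccc2)c1
F5 | step 5 | 1,3-bis(benzyloxy)-2-ethynyl-5-methoxybenzene | COc1cc(OCc2ccccc2)c(C#C)c(OCc2ccccc2)c1
F6 | step 5 | 3-[4-(benzyloxy)phenyl]-N-methoxy-N-methylpropanamide | CON(C)C(=O)CCc1ccc(OCc2ccccc2)cc1
F7 | step 5 | 1-[2,6-bis(benzyloxy)-4-methoxyphenyl]-5-[4-(benzyloxy)phenyl]pent-1-yn-3-one | COc1cc(OCc2ccccc2)c(C#CC(=O)CCc2ccc(OCc3ccccc3)cc2)c(OCc2ccccc2)c1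
F8 | step 9 | 4-[(2S,4R,6S)-4-[3-acetyl-2-hydroxy-4-methoxy-6-(methoxymethoxy)phenyl]-6-{2-[4-(methoxymethoxy)phenyl]ethyl}oxan-2-yl]phenyl acetate | COc1cc(OCOC)c([C@@H]2C[C@H](CCc3ccc(OCOC)cc3)O[C@H](c3ccc(OC(C)=O)cc3)C2)c(O)c1C(C)=O
F9 | step 9 | (E)-1-{2-hydroxy-3-[(2S,4R,6S)-2-(4-hydroxyphenyl)-6-{2-[4-(methoxymethoxy)phenyl]ethyl}oxan-4-yl]-6-methoxy-4-(methoxymethoxy)phenyl}-3-[4-(methoxymethoxy)phenyl]prop-2-en-1-one | COc1cc(OCOC)c([C@@H]2C[C@H](CCc3ccc(OCOC)cc3)O[C@H](c3ccc(O)cc3)C2)c(O)c1C(=O)/C=C/c1ccc(OCOC)cc1
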